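**Retrosynthetic overview**
- The target is a flavonol with rings A and B bought preformed; only ring C is built, and it is the last ring formed.
- Last step: hydrogenolysis of four benzyl ethers; both OMe groups are carried from the starting materials.
- Ring C (pyranone with 3-OH) comes from Algar–Flynn–Oyamada oxidative cyclisation of a 2'-hydroxychalcone, itself made by Claisen–Schmidt condensation.
- Ring A ketone: 2,6-dihydroxy-4-methoxyacetophenone, Elbs para-hydroxylation (symmetry makes the site unambiguous), then selective bis-benzylation leaving the hindered chelated 2-OH free.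
- Ring B aldehyde: 3,5-dihydroxy-4-methoxybenzaldehyde, bis-benzylated.

Assumption: the target has no stereocentre (it is achiral), so no enantiocontrol is needed; compounds 1 and 5 are taken as catalogue chemicals.

**Route**

Step 1
Reactants: 1 1-(2,6-dihydroxy-4-methoxyphenyl)ethan-1-one
Product: 3 1-(2,3,6-trihydroxy-4-methoxyphenyl)ethan-1-one, via potassium aryl sulfate 2 (not isolated)
Conditions: K2S2O8 (1.1 equiv), aq KOH, 10–20 °C, 24 h; then aq HCl, 90 °C, N2
Reagents that add atoms: potassium peroxodisulfate, [K+].[K+].[O-]S(=O)(=O)OOS(=O)(=O)[O-]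
Why: Elbs persulfate oxidation, in which the phenoxide attacks the peroxide oxygen through the carbon para to an OH (C3 and C5 are equivalent by symmetry, so only one product can form) and the aryl sulfate is then hydrolysed by acid.

Step 2
Reactants: 3 1-(2,3,6-trihydroxy-4-methoxyphenyl)ethan-1-one
Product: 4 1-[3,6-bis(benzyloxy)-2-hydroxy-4-methoxyphenyl]ethan-1-one
Conditions: BnBr (2.1 equiv), K2CO3 (2.5 equiv), acetone, reflux, N2
Reagents that add atoms: benzyl bromide, BrCc1ccccc1
Why: Williamson etherification takes the non-chelated 3-OH and the less hindered 6-OH, while the 2-OH, flanked by the acetyl group and the new 3-OBn and hydrogen-bonded to the carbonyl, stays free.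

Step 3
Reactants: 5 3,5-dihydroxy-4-methoxybenzaldehyde
Product: 6 3,5-bis(benzyloxy)-4-methoxybenzaldehyde
Conditions: BnBr (2.2 equiv), K2CO3 (3 equiv), DMF, 60 °C
Reagents that add atoms: benzyl bromide, BrCc1ccccc1
Why: Williamson etherification of both equivalent phenols masks the acidic OH groups that would deactivate the aldehyde in the base-mediated condensation.

Step 4
Reactants: 4 1-[3,6-bis(benzyloxy)-2-hydroxy-4-methoxyphenyl]ethan-1-one; 6 3,5-bis(benzyloxy)-4-methoxybenzaldehyde
Product: 8 (2E)-1-[3,6-bis(benzyloxy)-2-hydroxy-4-methoxyphenyl]-3-[3,5-bis(benzyloxy)-4-methoxyphenyl]prop-2-en-1-one, via racemic aldol adduct 7 (not isolated)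
Conditions: KOH (50% aq), EtOH/THF, rt, 48 h
Reagents that add atoms: none
Why: Claisen–Schmidt condensation, in which the methyl ketone enolate adds to the non-enolisable aldehyde and E1cB dehydration gives the conjugated E-enone.

Step 5
Reactants: 8 (2E)-1-[3,6-bis(benzyloxy)-2-hydroxy-4-methoxyphenyl]-3-[3,5-bis(benzyloxy)-4-methoxyphenyl]prop-2-en-1-one
Product: 10 5,8-bis(benzyloxy)-2-[3,5-bis(benzyloxy)-4-methoxyphenyl]-3-hydroxy-7-methoxy-4H-chromen-4-one, via racemic trans-dihydroflavonol 9 (not isolated)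
Conditions: 30% H2O2, aq NaOH, MeOH/THF, 0 °C to rt
Reagents that add atoms: hydrogen peroxide, OO
Why: Algar–Flynn–Oyamada oxidation, in which the 2'-phenoxide closes ring C onto the enone while alkaline peroxide oxygenates C3, and the dihydroflavonol is dehydrogenated in situ, erasing its two transient stereocentres.

Step 6
Reactants: 10 5,8-bis(benzyloxy)-2-[3,5-bis(benzyloxy)-4-methoxyphenyl]-3-hydroxy-7-methoxy-4H-chromen-4-one
Product: 11 2-(3,5-dihydroxy-4-methoxyphenyl)-3,5,8-trihydroxy-7-methoxy-4H-chromen-4-one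
Conditions: H2 (1 atm), 10% Pd/C, THF/MeOH, rt; filtered and concentrated under N2
Reagents that add atoms: none
Why: Catalytic hydrogenolysis cleaves the four benzylic C–O bonds while the methyl ethers and the conjugated chromenone survive.

**Compound list**

1 | 1-(2,6-dihydroxy-4-methoxyphenyl)ethan-1-one | CC(=O)c1c(O)cc(OC)cc1O | starting material
2 | potassium 3-acetyl-2,4-dihydroxy-6-methoxyphenyl sulfate | CC(=O)c1c(O)cc(OC)c(OS(=O)(=O)[O-])c1O.[K+] | intermediate
3 | 1-(2,3,6-trihydroxy-4-methoxyphenyl)ethan-1-one | CC(=O)c1c(O)cc(OC)c(O)c1O | intermediate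
4 | 1-[3,6-bis(benzyloxy)-2-hydroxy-4-methoxyphenyl]ethan-1-one | CC(=O)c1c(OCc2ccccc2)cc(OC)c(OCc2ccccc2)c1O | intermediate
5 | 3,5-dihydroxy-4-methoxybenzaldehyde | COc1c(O)cc(C=O)cc1O | starting material
6 | 3,5-bis(benzyloxy)-4-methoxybenzaldehyde | COc1c(OCc2ccccc2)cc(C=O)cc1OCc1ccccc1 | intermediate
7 | racemic 1-[3,6-bis(benzyloxy)-2-hydroxy-4-methoxyphenyl]-3-[3,5-bis(benzyloxy)-4-methoxyphenyl]-3-hydroxypropan-1-one (aldol adduct) | COc1cc(OCc2ccccc2)c(C(=O)CC(O)c2cc(OCc3ccccc3)c(OC)c(OCc3ccccc3)c2)c(O)c1OCc1ccccc1 | intermediate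
8 | (2E)-1-[3,6-bis(benzyloxy)-2-hydroxy-4-methoxyphenyl]-3-[3,5-bis(benzyloxy)-4-methoxyphenyl]prop-2-en-1-one | COc1cc(OCc2ccccc2)c(C(=O)/C=C/c2cc(OCc3ccccc3)c(OC)c(OCc3ccccc3)c2)c(O)c1OCc1ccccc1 | intermediate
9 | racemic trans-5,8-bis(benzyloxy)-2-[3,5-bis(benzyloxy)-4-methoxyphenyl]-3-hydroxy-7-methoxy-2,3-dihydro-4H-chromen-4-one (2R,3R enantiomer drawn) | O=C1c2c(OCc3ccccc3)cc(OC)c(OCc3ccccc3)c2O[C@H](c2cc(OCc3ccccc3)c(OC)c(OCc3ccccc3)c2)[C@H]1O | intermediate
10 | 5,8-bis(benzyloxy)-2-[3,5-bis(benzyloxy)-4-methoxyphenyl]-3-hydroxy-7-methoxy-4H-chromen-4-one | COc1cc(OCc2ccccc2)c2c(=O)c(O)c(-c3cc(OCc4ccccc4)c(OC)c(OCc4ccccc4)c3)oc2c1OCc1ccccc1 | intermediate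
11 | 2-(3,5-dihydroxy-4-methoxyphenyl)-3,5,8-trihydroxy-7-methoxy-4H-chromen-4-one | COc1cc(O)c2c(=O)c(O)c(-c3cc(O)c(OC)c(O)c3)oc2c1O | target

**Count**

Total steps: 6. Longest linear sequence: 5 (steps 1, 2, 4, 5, 6); step 3 is the side branch.

**Three steps most likely to fail**

Step 1 (Elbs oxidation: typically modest conversion, and the hydroquinone product is easily over-oxidised in base). The fallback sets out from 1 and replaces persulfate by a formylation/oxidation sequence. Vilsmeier–Haack reaction (POCl3, DMF, MeCN, 0 °C to rt) at the single kind of free ring position gives [(3-acetyl-2,4-dihydroxy-6-methoxyphenyl)methylidene]dimethylammonium chloride F1. Aqueous NaOAc hydrolyses it to 3-acetyl-2,4-dihydroxy-6-methoxybenzaldehyde F2. Dakin oxidation (H2O2, aq NaOH, 0 °C, N2) then converts the formyl group, which is ortho and para to free OH groups, into 3-acetyl-2,4-dihydroxy-6-methoxyphenyl formate F3. This is saponified in the same pot, and the fallback comes back to the route at 3.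

Step 2 (regioselectivity between the two chelated OH groups; some tri-benzylation). The fallback sets out from 3 and swaps kinetic alkylation for chelation-controlled dealkylation. Exhaustive benzylation (BnBr excess, K2CO3, DMF, 80 °C) gives 1-[2,3,6-tris(benzyloxy)-4-methoxyphenyl]ethan-1-one F4. BCl3 (1.1 equiv, CH2Cl2, −78 °C) then removes one benzyl group ortho to the carbonyl, preferentially the doubly flanked and most strained 2-O-benzyl. The fallback comes back to the route at 4.

Step 5 (chalcones with a 6'-alkoxy group can divert to aurones under Algar–Flynn–Oyamada conditions). The fallback sets out from 8 and separates ring closure from C3 oxygenation. Oxidative cyclisation (I2 cat., DMSO, 120 °C) gives 5,8-bis(benzyloxy)-2-[3,5-bis(benzyloxy)-4-methoxyphenyl]-7-methoxy-4H-chromen-4-one F5. Dimethyldioxirane (acetone/CH2Cl2, 0 °C) epoxidises the C2–C3 double bond to the racemic flavone 2,3-epoxide F6. Catalytic p-TsOH isomerises it to the 3-hydroxyflavone, and the fallback comes back to the route at 10.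

**Further compounds**

F1 | step 1 | [(3-acetyl-2,4-dihydroxy-6-methoxyphenyl)methylidene]dimethylammonium chloride | CC(=O)c1c(O)cc(OC)c(C=[N+](C)C)c1O.[Cl-]
F2 | step 1 | 3-acetyl-2,4-dihydroxy-6-methoxybenzaldehyde | CC(=O)c1c(O)cc(OC)c(C=O)c1O
F3 | step 1 | 3-acetyl-2,4-dihydroxy-6-methoxyphenyl formate | CC(=O)c1c(O)cc(OC)c(OC=O)c1O
F4 | step 2 | 1-[2,3,6-tris(benzyloxy)-4-methoxyphenyl]ethan-1-one | CC(=O)c1c(OCc2ccccc2)cc(OC)c(OCc2ccccc2)c1OCc1ccccc1
F5 | step 5 | 5,8-bis(benzyloxy)-2-[3,5-bis(benzyloxy)-4-methoxyphenyl]-7-methoxy-4H-chromen-4-one | COc1cc(OCc2ccccc2)c2c(=O)cc(-c3cc(OCc4ccccc4)c(OC)c(OCc4ccccc4)c3)oc2c1OCc1ccccc1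
F6 | step 5 | racemic 5,8-bis(benzyloxy)-2-[3,5-bis(benzyloxy)-4-methoxyphenyl]-2,3-epoxy-7-methoxy-2,3-dihydro-4H-chromen-4-one (one enantiomer drawn) | COc1cc(OCc2ccccc2)c2c(c1OCc1ccccc1)O[C@@]1(c3cc(OCc4ccccc4)c(OC)c(OCc4ccccc4)c3)O[C@H]1C2=O
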